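## Retrosynthetic overview

1. The pyran ring (O1–C2–C3–C4–C4a–C8a) is cut at both of its bonds to the arene, C4–C4a and O1–C8a. A Pd/norbornene (Catellani-type) annulation joins a 4-iodo-3-methylphenol ether to a γ-bromo tertiary alcohol; the C8 methyl group is the ortho blocker, and C2 arrives intact from a Sharpless epoxide of geraniol.
2. The side chain is cut at C4'–C5'. Zweifel olefination of a (Z)-alkenyl iodide (C1'–C4', made from the prenyl end of the annulation product) with a primary boronic ester (C5'–C13') sets the 3'E olefin.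
3. The C5'–C13' unit comes from the enantiomeric epoxygeraniol. Payne rearrangement with sulfonium ylide homologation turns the 2,3-epoxy alcohol into the erythro 7'S,8'R diol carrying a vinyl handle (C5'=C6').
4. Both C10 halves are geraniol; the three stereocentres come from two Sharpless epoxidations (L- and D-tartrate). The only ring formed is the pyran ring, in step 5.

Key step: step 5

Remark: read from the SMILES, the target is the (2S)-chroman with a (7'S,8'R) diol, i.e. the erythro diol that corresponds to anti addition across a 7'E olefin; the route is built for exactly this isomer.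

## Route

Step 1
Reactants: 1 geraniol
Product: 2 (2S,3S)-2,3-epoxygeraniol
Conditions: Ti(OiPr)4 (5 mol%), L-(+)-diethyl tartrate (6 mol%), t-BuOOH, 4 Å MS, CH2Cl2, −20 °C
Reagents that add atoms: tert-butyl hydroperoxide, CC(C)(C)OO
Why: Sharpless asymmetric epoxidation touches only the allylic 2,3-olefin, and L-(+)-tartrate selects the face that gives the (2S,3S)-epoxide, which fixes the future C2 of the chroman (geraniol C3).

Step 2
Reactants: 2 (2S,3S)-2,3-epoxygeraniol
Product: 3 (3S)-3,7-dimethyloct-6-ene-1,3-diol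
Conditions: Red-Al, THF, 0 °C to rt
Reagents that add atoms: none
Why: Alkoxide-directed hydride delivery opens the 2,3-epoxy alcohol at C2 (Red-Al reduction to the 1,3-diol), so the tertiary C–O bond and its configuration are not touched.

Step 3
Reactants: 3 (3S)-3,7-dimethyloct-6-ene-1,3-diol
Product: 4 (3S)-1-bromo-3,7-dimethyloct-6-en-3-ol
Conditions: CBr4, PPh3, CH2Cl2, 0 °C
Reagents that add atoms: carbon tetrabromide, BrC(Br)(Br)Br
Why: Appel bromination should be selective for the primary hydroxyl, since the hindered tertiary alcohol does not form the alkoxyphosphonium salt at 0 °C.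

Step 4
Reactants: 5 4-iodo-3-methylphenol
Product: 6 1-iodo-4-(methoxymethoxy)-2-methylbenzene
Conditions: MOMCl, i-Pr2NEt, CH2Cl2, 0 °C to rt
Reagents that add atoms: chloromethyl methyl ether, COCCl
Why: Simple O-alkylation gives a base-stable MOM ether that survives the Pd/base, ylide and organolithium steps and falls off with acid at the end.

Step 5
Reactants: 4 (3S)-1-bromo-3,7-dimethyloct-6-en-3-ol; 6 1-iodo-4-(methoxymethoxy)-2-methylbenzene (1.3 equiv)
Product: 7 (2S)-6-(methoxymethoxy)-2,8-dimethyl-2-(4-methylpent-3-en-1-yl)-3,4-dihydro-2H-chromene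
Conditions: Pd(OAc)2 (10 mol%), RuPhos (20 mol%), norbornene (1.5 equiv), Cs2CO3 (3 equiv), toluene/DME, 100 °C
Reagents that add atoms: none
Why: Proposed new method: Pd(0) inserts into the C–I bond of 6, norbornene carbopalladation and ortho C–H palladation give the aryl-norbornyl palladacycle, the primary bromide of 4 alkylates the ortho carbon through Pd(IV) (C4–C4a bond), and norbornene is extruded because both ortho positions are then substituted. The resulting aryl–Pd(II) carries the tertiary alcohol on the new ortho chain, and base-assisted alkoxide binding followed by C(sp2)–O reductive elimination closes the pyran ring (O1–C8a bond, six-membered ring by intramolecular aryl etherification). The closest known reactions are the Pd/norbornene annulations of aryl iodides with N-protected bromoalkylamines (ortho alkylation, then ipso C–N coupling) and with epoxides (ortho alkylation, then ipso C–O coupling to dihydrobenzofurans), together with the Pd-catalysed intramolecular etherification of aryl halides by tertiary alcohols to chromans. No stereocentre is formed: the C2–O bond of the carbinol is never broken, so the (S) configuration of 4 should pass into 7 unchanged. The step needs mono-ortho-alkylation and ipso C–O coupling instead of ipso reduction; the C8 methyl group blocks the second ortho position and forces norbornene extrusion, and the tertiary alkoxide has no hydrogen on the carbinol carbon, so β-hydride elimination cannot divert the Pd alkoxide.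

Step 6
Reactants: 7 (2S)-6-(methoxymethoxy)-2,8-dimethyl-2-(4-methylpent-3-en-1-yl)-3,4-dihydro-2H-chromene
Product: 8 3-[(2R)-6-(methoxymethoxy)-2,8-dimethyl-3,4-dihydro-2H-chromen-2-yl]propanal
Conditions: OsO4 (2 mol%), NaIO4 (4 equiv), 2,6-lutidine, dioxane/H2O, rt
Reagents that add atoms: osmium tetroxide, O=[Os](=O)(=O)=O (catalytic oxygen carrier); sodium periodate, [Na+].[O-]I(=O)(=O)=O
Why: Lemieux–Johnson cleavage of the only olefin should give the aldehyde without the arene oxidation that ozone could cause on this electron-rich ring; the descriptor changes to R by CIP rules only, with the same spatial arrangement.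

Step 7
Reactants: 8 3-[(2R)-6-(methoxymethoxy)-2,8-dimethyl-3,4-dihydro-2H-chromen-2-yl]propanal
Product: 9 (2S)-2-[(3Z)-4-iodopent-3-en-1-yl]-6-(methoxymethoxy)-2,8-dimethyl-3,4-dihydro-2H-chromene
Conditions: EtPPh3I, n-BuLi, THF, rt; I2, −78 °C; NaHMDS, −20 °C; then 8, −78 to −20 °C
Reagents that add atoms: ethyltriphenylphosphonium iodide, CC[P+](c1ccccc1)(c1ccccc1)c1ccccc1.[I-]; iodine, II
Why: The Stork–Zhao-type α-iodoethylidene Wittig reaction of aldehydes should give the (Z)-2-iodo-2-alkene (iodine cis to the chain) through the kinetically controlled cis-oxaphosphetane of the non-stabilised ylide.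

Step 8
Reactants: 1 geraniol
Product: 10 (2R,3R)-2,3-epoxygeraniol
Conditions: Ti(OiPr)4 (5 mol%), D-(−)-diethyl tartrate (6 mol%), t-BuOOH, 4 Å MS, CH2Cl2, −20 °C
Reagents that add atoms: tert-butyl hydroperoxide, CC(C)(C)OO
Why: Sharpless asymmetric epoxidation with D-(−)-tartrate gives the enantiomeric epoxide and so sets C8' (geraniol C3, kept) and C7' (geraniol C2, to be inverted) together in one catalytic step.

Step 9
Reactants: 10 (2R,3R)-2,3-epoxygeraniol
Product: 12 (3S,4R)-4,8-dimethylnona-1,7-diene-3,4-diol, via Payne-rearranged epoxy alcohol 11 (not isolated)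
Conditions: Me3S+ I− (4 equiv), n-BuLi (4 equiv), THF, −10 °C to rt
Reagents that add atoms: trimethylsulfonium iodide, C[S+](C)C.[I-]
Why: Under basic aprotic conditions the alkoxide of 10 equilibrates by Payne rearrangement (SN2 at geraniol C2, inversion, giving C7' S) to the terminal epoxide 11, which alone is opened at its CH2 carbon by dimethylsulfonium methylide; base-induced loss of dimethyl sulfide then gives the vinyl group (the known ylide homologation of 2,3-epoxy alcohols to ene-diols), so the erythro diol forms with C8' untouched.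

Step 10
Reactants: 12 (3S,4R)-4,8-dimethylnona-1,7-diene-3,4-diol
Product: 13 (4R,5S)-5-ethenyl-2,2,4-trimethyl-4-(4-methylpent-3-en-1-yl)-1,3-dioxolane
Conditions: 2,2-dimethoxypropane, PPTS (cat.), CH2Cl2, rt
Reagents that add atoms: 2,2-dimethoxypropane, COC(C)(C)OC
Why: Acid-catalysed transacetalisation closes the five-membered acetonide on the 1,2-diol and masks both hydroxyls for the borane and organolithium steps.

Step 11
Reactants: 13 (4R,5S)-5-ethenyl-2,2,4-trimethyl-4-(4-methylpent-3-en-1-yl)-1,3-dioxolane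
Product: 14 2-{2-[(4S,5R)-2,2,5-trimethyl-5-(4-methylpent-3-en-1-yl)-1,3-dioxolan-4-yl]ethyl}-4,4,5,5-tetramethyl-1,3,2-dioxaborolane
Conditions: [Ir(cod)Cl]2 (1.5 mol%), dppe (3 mol%), pinacolborane, CH2Cl2, rt
Reagents that add atoms: pinacolborane, CC1(C)OBOC1(C)C
Why: Ir-catalysed hydroboration is anti-Markovnikov and selective for the monosubstituted vinyl group over the trisubstituted olefin, and it places boron on C5', 1,3 to the acetal oxygen, where no β-alkoxy elimination is possible.

Step 12
Reactants: 9 (2S)-2-[(3Z)-4-iodopent-3-en-1-yl]-6-(methoxymethoxy)-2,8-dimethyl-3,4-dihydro-2H-chromene; 14 2-{2-[(4S,5R)-2,2,5-trimethyl-5-(4-methylpent-3-en-1-yl)-1,3-dioxolan-4-yl]ethyl}-4,4,5,5-tetramethyl-1,3,2-dioxaborolane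
Product: 17 (2S)-6-(methoxymethoxy)-2,8-dimethyl-2-{(3E)-4-methyl-6-[(4S,5R)-2,2,5-trimethyl-5-(4-methylpent-3-en-1-yl)-1,3-dioxolan-4-yl]hex-3-en-1-yl}-3,4-dihydro-2H-chromene, via alkenyllithium 15 (not isolated), via lithium boronate complex 16 (not isolated)
Conditions: 9, t-BuLi (2.05 equiv), THF/Et2O, −78 °C; 14, −78 to 0 °C; I2, THF, −78 °C; NaOMe, MeOH, −78 °C to rt
Reagents that add atoms: none
Why: Zweifel olefination: I/Li exchange with retention, boronate formation, iodine-induced 1,2-migration of the primary alkyl group and anti elimination invert the alkene geometry, so the (Z)-iodide (iodine cis to C2') should give the 3'E olefin (C5' trans to C2') stereospecifically.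

Step 13
Reactants: 17 (2S)-6-(methoxymethoxy)-2,8-dimethyl-2-{(3E)-4-methyl-6-[(4S,5R)-2,2,5-trimethyl-5-(4-methylpent-3-en-1-yl)-1,3-dioxolan-4-yl]hex-3-en-1-yl}-3,4-dihydro-2H-chromene
Product: 18 (2S)-2-[(3E,7S,8R)-7,8-dihydroxy-4,8,12-trimethyltrideca-3,11-dien-1-yl]-2,8-dimethyl-3,4-dihydro-2H-chromen-6-ol (target)
Conditions: 2 M HCl, MeOH/THF, 35–40 °C
Reagents that add atoms: none
Why: Acid hydrolysis removes the acetonide and the aryl MOM acetal in one operation; the isolated trisubstituted olefins and the non-allylic tertiary alcohol should tolerate dilute acid at this temperature.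

## Compound list

1 | geraniol, (2E)-3,7-dimethylocta-2,6-dien-1-ol | CC(C)=CCC/C(C)=C/CO | starting material
2 | (2S,3S)-2,3-epoxygeraniol, [(2S,3S)-3-methyl-3-(4-methylpent-3-en-1-yl)oxiran-2-yl]methanol | OC[C@@H]1O[C@@]1(C)CCC=C(C)C | intermediate
3 | (3S)-3,7-dimethyloct-6-ene-1,3-diol | OCC[C@@](C)(O)CCC=C(C)C | intermediate
4 | (3S)-1-bromo-3,7-dimethyloct-6-en-3-ol | BrCC[C@@](C)(O)CCC=C(C)C | intermediate
5 | 4-iodo-3-methylphenol | Cc1cc(O)ccc1I | starting material
6 | 1-iodo-4-(methoxymethoxy)-2-methylbenzene | COCOc1ccc(I)c(C)c1 | intermediate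
7 | (2S)-6-(methoxymethoxy)-2,8-dimethyl-2-(4-methylpent-3-en-1-yl)-3,4-dihydro-2H-chromene | CC(C)=CCC[C@@]1(C)CCc2cc(OCOC)cc(C)c2O1 | intermediate
8 | 3-[(2R)-6-(methoxymethoxy)-2,8-dimethyl-3,4-dihydro-2H-chromen-2-yl]propanal | O=CCC[C@@]1(C)CCc2cc(OCOC)cc(C)c2O1 | intermediate
9 | (2S)-2-[(3Z)-4-iodopent-3-en-1-yl]-6-(methoxymethoxy)-2,8-dimethyl-3,4-dihydro-2H-chromene | C/C(I)=C/CC[C@@]1(C)CCc2cc(OCOC)cc(C)c2O1 | intermediate
10 | (2R,3R)-2,3-epoxygeraniol, [(2R,3R)-3-methyl-3-(4-methylpent-3-en-1-yl)oxiran-2-yl]methanol | OC[C@H]1O[C@]1(C)CCC=C(C)C | intermediate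
11 | (2R)-6-methyl-2-[(2S)-oxiran-2-yl]hept-5-en-2-ol (Payne isomer of 10) | CC(C)=CCC[C@@](C)(O)[C@@H]1CO1 | intermediate
12 | (3S,4R)-4,8-dimethylnona-1,7-diene-3,4-diol | CC(C)=CCC[C@@](C)(O)[C@@H](O)C=C | intermediate
13 | (4R,5S)-5-ethenyl-2,2,4-trimethyl-4-(4-methylpent-3-en-1-yl)-1,3-dioxolane | CC(C)=CCC[C@@]1(C)OC(C)(C)O[C@H]1C=C | intermediate
14 | 2-{2-[(4S,5R)-2,2,5-trimethyl-5-(4-methylpent-3-en-1-yl)-1,3-dioxolan-4-yl]ethyl}-4,4,5,5-tetramethyl-1,3,2-dioxaborolane | CC(C)=CCC[C@@]1(C)OC(C)(C)O[C@H]1CCB2OC(C)(C)C(C)(C)O2 | intermediate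
15 | {(2E)-5-[(2S)-6-(methoxymethoxy)-2,8-dimethyl-3,4-dihydro-2H-chromen-2-yl]pent-2-en-2-yl}lithium (Li cis to the chain, geometry of 9 kept) | C/C([Li])=C/CC[C@@]1(C)CCc2cc(OCOC)cc(C)c2O1 | intermediate
16 | lithium alkenyl(alkyl)pinacolatoborate formed from 15 and 14 | [Li+].CC(C)=CCC[C@@]1(C)OC(C)(C)O[C@H]1CC[B-]2(OC(C)(C)C(C)(C)O2)/C(C)=C\CC[C@@]3(C)CCc4cc(OCOC)cc(C)c4O3 | intermediate
17 | (2S)-6-(methoxymethoxy)-2,8-dimethyl-2-{(3E)-4-methyl-6-[(4S,5R)-2,2,5-trimethyl-5-(4-methylpent-3-en-1-yl)-1,3-dioxolan-4-yl]hex-3-en-1-yl}-3,4-dihydro-2H-chromene | CC(C)=CCC[C@@]1(C)OC(C)(C)O[C@H]1CC/C(C)=C/CC[C@@]2(C)CCc3cc(OCOC)cc(C)c3O2 | intermediate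
18 | (2S)-2-[(3E,7S,8R)-7,8-dihydroxy-4,8,12-trimethyltrideca-3,11-dien-1-yl]-2,8-dimethyl-3,4-dihydro-2H-chromen-6-ol | CC(C)=CCC[C@@](C)(O)[C@@H](O)CC/C(C)=C/CC[C@@]1(C)CCc2cc(O)cc(C)c2O1 | target

## Step count and risks

Total step count: 13. Longest linear sequence: 8 steps (1, 2, 3, 5, 6, 7, 12, 13).

**Step 5 (Proposed new method).** The aryl–Pd(II) formed after ortho alkylation may be reduced or may insert norbornene again before the hindered tertiary alkoxide can bind and undergo C–O reductive elimination; the base may also close 4 to an oxetane. The fallback stitches the two arene bonds one after the other by known couplings and sets out from 2. Iodination (PPh3, I2, imidazole) should give (2S,3R)-3-(iodomethyl)-2-methyl-2-(4-methylpent-3-en-1-yl)oxirane F1, and zinc dust in refluxing ethanol should open it reductively to (3S)-linalool F2 with the tertiary C–O bond retained. Hydroboration of the vinyl group with 9-BBN (2.2 equiv) would give (3R)-1-(9-borabicyclo[3.3.1]nonan-9-yl)-3,7-dimethyloct-6-en-3-ol F3 (same spatial arrangement, descriptor changed by CIP). The arene partner would come from commercial 4-amino-3-methylphenol: NaH then MOMCl to 4-(methoxymethoxy)-2-methylaniline F4, I2/NaHCO3 to 2-iodo-4-(methoxymethoxy)-6-methylaniline F5, and t-BuONO/CuBr2 in MeCN to 2-bromo-1-iodo-5-(methoxymethoxy)-3-methylbenzene F6. B-alkyl Suzuki coupling of F3 at the C–I bond of F6 (Pd(dppf)Cl2, K3PO4, DMF/H2O) would give (3S)-1-[2-bromo-5-(methoxymethoxy)-3-methylphenyl]-3,7-dimethyloct-6-en-3-ol F7. Pd-catalysed intramolecular etherification (Pd(OAc)2, 2-(di-tert-butylphosphino)-1,1'-binaphthyl, Cs2CO3, toluene, 80 °C) would then return to the route at 7.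

**Step 9.** Under aprotic conditions the Payne equilibrium may lie too far on the side of the trisubstituted epoxide or be too slow, so that the ylide is consumed by proton transfer and 10 is recovered or isomerised. The fallback runs the C1 opening under the classic aqueous Payne conditions and then homologates a protected terminal epoxide; it sets out from 10. PhSH and NaOH in t-BuOH/H2O should give (2R,3R)-3,7-dimethyl-1-(phenylsulfanyl)oct-6-ene-2,3-diol F8. S-Methylation (Me3OBF4, CH2Cl2) and ring closure with NaH would give 11 as an isolated compound, and TMSCl/imidazole would give trimethyl({(2R)-6-methyl-2-[(2S)-oxiran-2-yl]hept-5-en-2-yl}oxy)silane F9, which can no longer rearrange back. Opening with dimethylsulfonium methylide and elimination would give (3S,4R)-4,8-dimethyl-4-[(trimethylsilyl)oxy]nona-1,7-dien-3-ol F10, and K2CO3 in MeOH would return to the route at 12.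

**Step 12.** Boronate formation between the hindered α-methyl alkenyllithium and 14 may be incomplete, iodine may attack the electron-rich olefins, and any E-iodide carried from step 7 would appear as the 3'Z isomer. The fallback makes the same C4'–C5' bond by a stereoretentive Suzuki coupling of an (E)-iodide and sets out from 8, so it also bypasses step 7. Ohira–Bestmann homologation should give (2S)-2-(but-3-yn-1-yl)-6-(methoxymethoxy)-2,8-dimethyl-3,4-dihydro-2H-chromene F11, and n-BuLi then MeI would give (2S)-6-(methoxymethoxy)-2,8-dimethyl-2-(pent-3-yn-1-yl)-3,4-dihydro-2H-chromene F12. Hydrozirconation with excess Cp2Zr(H)Cl at 50 °C (Zr at the methyl-bearing carbon under thermodynamic control) followed by I2 would give (2S)-2-[(3E)-4-iodopent-3-en-1-yl]-6-(methoxymethoxy)-2,8-dimethyl-3,4-dihydro-2H-chromene F13. Hydroboration of 13 with 9-BBN would give 9-{2-[(4S,5R)-2,2,5-trimethyl-5-(4-methylpent-3-en-1-yl)-1,3-dioxolan-4-yl]ethyl}-9-borabicyclo[3.3.1]nonane F14, and B-alkyl Suzuki coupling with F13 (Pd(dppf)Cl2, AsPh3, Cs2CO3, DMF/THF/H2O) would return to the route at 17.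

## Further compounds

F1 | step 5 | (2S,3R)-3-(iodomethyl)-2-methyl-2-(4-methylpent-3-en-1-yl)oxirane | IC[C@@H]1O[C@@]1(C)CCC=C(C)C
F2 | step 5 | (3S)-linalool, (3S)-3,7-dimethylocta-1,6-dien-3-ol | C=C[C@@](C)(O)CCC=C(C)C
F3 | step 5 | (3R)-1-(9-borabicyclo[3.3.1]nonan-9-yl)-3,7-dimethyloct-6-en-3-ol | CC(C)=CCC[C@](C)(O)CCB1C2CCCC1CCC2
F4 | step 5 | 4-(methoxymethoxy)-2-methylaniline | COCOc1ccc(N)c(C)c1
F5 | step 5 | 2-iodo-4-(methoxymethoxy)-6-methylaniline | COCOc1cc(C)c(N)c(I)c1
F6 | step 5 | 2-bromo-1-iodo-5-(methoxymethoxy)-3-methylbenzene | COCOc1cc(C)c(Br)c(I)c1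
F7 | step 5 | (3S)-1-[2-bromo-5-(methoxymethoxy)-3-methylphenyl]-3,7-dimethyloct-6-en-3-ol | CC(C)=CCC[C@](C)(O)CCc1cc(OCOC)cc(C)c1Br
F8 | step 9 | (2R,3R)-3,7-dimethyl-1-(phenylsulfanyl)oct-6-ene-2,3-diol | CC(C)=CCC[C@@](C)(O)[C@@H](O)CSc1ccccc1
F9 | step 9 | trimethyl({(2R)-6-methyl-2-[(2S)-oxiran-2-yl]hept-5-en-2-yl}oxy)silane | CC(C)=CCC[C@@](C)(O[Si](C)(C)C)[C@@H]1CO1
F10 | step 9 | (3S,4R)-4,8-dimethyl-4-[(trimethylsilyl)oxy]nona-1,7-dien-3-ol | CC(C)=CCC[C@@](C)(O[Si](C)(C)C)[C@@H](O)C=C
F11 | step 12 | (2S)-2-(but-3-yn-1-yl)-6-(methoxymethoxy)-2,8-dimethyl-3,4-dihydro-2H-chromene | C#CCC[C@@]1(C)CCc2cc(OCOC)cc(C)c2O1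
F12 | step 12 | (2S)-6-(methoxymethoxy)-2,8-dimethyl-2-(pent-3-yn-1-yl)-3,4-dihydro-2H-chromene | CC#CCC[C@@]1(C)CCc2cc(OCOC)cc(C)c2O1
F13 | step 12 | (2S)-2-[(3E)-4-iodopent-3-en-1-yl]-6-(methoxymethoxy)-2,8-dimethyl-3,4-dihydro-2H-chromene | C/C(I)=C\CC[C@@]1(C)CCc2cc(OCOC)cc(C)c2O1
F14 | step 12 | 9-{2-[(4S,5R)-2,2,5-trimethyl-5-(4-methylpent-3-en-1-yl)-1,3-dioxolan-4-yl]ethyl}-9-borabicyclo[3.3.1]nonane | CC(C)=CCC[C@@]1(C)OC(C)(C)O[C@H]1CCB2C3CCCC2CCC3
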